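**Assumption:** the target, bis(2,3,6-tribromo-4,5-dihydroxybenzyl) ether, has no stereocentre and a mirror plane, so there is only one stereoisomer to make; the route delivers that achiral compound.

## Retrosynthetic overview

1. 6 ⇐ 5: the four phenols are unmasked last by hydrazinolysis of aryl acetates.
2. Key disconnection: the CH2–O–CH2 unit of 5 is cut to two molecules of one aldehyde 3. In the forward direction a silane reductive homo-etherification reduces both formyl groups and forms the C–O bond in one operation, with no benzyl alcohol/benzyl halide pair.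
3. 3 ⇐ 2 ⇐ 1: acetylation and exhaustive ring bromination of 3,4-dihydroxybenzaldehyde.
4. Rings: none is built; both benzene rings are bought in 1 and are joined in step 3.

## Route

**Step 1**
Reactants: 1 3,4-dihydroxybenzaldehyde
Product: 2 2,3,6-tribromo-4,5-dihydroxybenzaldehyde
Conditions: Br2 (3.5 equiv), FeBr3 (5 mol %), AcOH, rt → 80 °C
Reagents that add atoms: bromine, BrBr
Why: Exhaustive electrophilic aromatic bromination: each free ring position (C2, C5, C6) is ortho or para to a hydroxyl, the two OH groups override the meta-directing formyl group, and the Lewis acid drives in the last, most deactivated position.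

**Step 2**
Reactants: 2 2,3,6-tribromo-4,5-dihydroxybenzaldehyde
Product: 3 3,4,6-tribromo-5-formyl-1,2-phenylene diacetate
Conditions: Ac2O (3 equiv), pyridine, DMAP (cat.), CH2Cl2, 0 °C → rt
Reagents that add atoms: acetic anhydride, CC(=O)OC(C)=O
Why: DMAP-catalysed O-acylation of the two acidic bromophenol hydroxyls; the acetates make the arene electron-poor, so the benzylic ether formed in step 3 cannot ionise and be over-reduced to the toluene.

**Step 3**
Reactants: 3 3,4,6-tribromo-5-formyl-1,2-phenylene diacetate (two molecules)
Product: 5 bis(4,5-diacetoxy-2,3,6-tribromobenzyl) ether, via benzylic triethylsilyl ether 4 (not isolated)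
Conditions: Et3SiH (1.2 equiv per CHO), Me3SiOSO2CF3 (TMSOTf, 10 mol %), CH2Cl2 (1 M), 0 °C → rt
Reagents that add atoms: none
Why: Lewis-acid-catalysed silane reductive homo-etherification of an aldehyde: the silyl-activated aldehyde is reduced by Et3SiH to silyl ether 4, which adds to a second activated aldehyde; loss of disiloxane gives an oxocarbenium ion that takes a second hydride, and the electron-poor aryl groups keep the product ether from ionising.

**Step 4**
Reactants: 5 bis(4,5-diacetoxy-2,3,6-tribromobenzyl) ether
Product: 6 bis(2,3,6-tribromo-4,5-dihydroxybenzyl) ether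
Conditions: N2H4·H2O (5 equiv), degassed THF, 0 °C → rt, Ar; then aq. citric acid
Reagents that add atoms: none
Why: Chemoselective hydrazinolysis of aryl acetates: bromine-flanked phenyl acetates are activated esters, the dibenzyl ether and aryl bromides are inert to hydrazine, and the reducing, alcohol-free medium protects the catechols from oxidation and the ether from solvolytic exchange.

## Compound list

1 | 3,4-dihydroxybenzaldehyde (protocatechualdehyde) | O=Cc1ccc(O)c(O)c1 | starting material
2 | 2,3,6-tribromo-4,5-dihydroxybenzaldehyde | O=Cc1c(Br)c(Br)c(O)c(O)c1Br | intermediate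
3 | 3,4,6-tribromo-5-formyl-1,2-phenylene diacetate | CC(=O)Oc1c(OC(C)=O)c(Br)c(C=O)c(Br)c1Br | intermediate
4 | 3,4,6-tribromo-5-[(triethylsilyloxy)methyl]-1,2-phenylene diacetate | CC[Si](CC)(CC)OCc1c(Br)c(Br)c(OC(C)=O)c(OC(C)=O)c1Br | intermediate
5 | bis(4,5-diacetoxy-2,3,6-tribromobenzyl) ether | CC(=O)Oc1c(OC(C)=O)c(Br)c(COCc2c(Br)c(OC(C)=O)c(OC(C)=O)c(Br)c2Br)c(Br)c1Br | intermediate
6 | bis(2,3,6-tribromo-4,5-dihydroxybenzyl) ether | Oc1c(O)c(Br)c(COCc2c(Br)c(O)c(O)c(Br)c2Br)c(Br)c1Br | target

## Summary

Total step count: 4. Longest linear sequence: 4 steps (1 → 2 → 3 → 5 → 6; the route is linear and step 3 joins two molecules of the same intermediate).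

## Steps most likely to fail, with fallbacks

**Step 3 (reductive homo-etherification).** The two ortho bromines hinder attack of silyl ether 4 on the second activated aldehyde, so the reaction may stop at the silyl ether. The fallback sets out from 3 and comes back at 5 by a two-component coupling. Aldehyde 3 is reduced with BH3·SMe2 in THF at 0 °C to the benzylic alcohol 3,4,6-tribromo-5-(hydroxymethyl)-1,2-phenylene diacetate F1. Half of it is converted with PBr3 in CH2Cl2 at 0 °C into 3,4,6-tribromo-5-(bromomethyl)-1,2-phenylene diacetate F2. The two halves are then joined under base-free, halophile-promoted etherification (AgOSO2CF3, 2,6-di-tert-butyl-4-methylpyridine, CH2Cl2, −20 °C → rt, dark), which the aryl acetates tolerate, to give 5.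

**Step 1 (tribromination).** The third bromine, at C6 between the formyl group and a bromine, may enter slowly, and ipso attack para to the 4-OH can expel the formyl group. The fallback sets out from 1 and comes back at 2; it brominates a ring that carries a methyl group, which cannot be expelled, and oxidises the benzylic carbon afterwards.
- Hydrogenolysis of 1 (H2, Pd/C as palladium metal on carbon, AcOH, cat. HCl) gives 4-methylbenzene-1,2-diol F3, which can also simply be bought.
- Br2 (3.1 equiv) in CHCl3/AcOH at 0 °C → rt gives 3,4,6-tribromo-5-methylbenzene-1,2-diol F4.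
- Ac2O/pyridine gives 3,4,6-tribromo-5-methyl-1,2-phenylene diacetate F5.
- Radical benzylic dibromination (NBS 2.5 equiv, AIBN, PhCF3, reflux) gives 3,4,6-tribromo-5-(dibromomethyl)-1,2-phenylene diacetate F6.
- Hot aqueous H2SO4/AcOH (100 °C) hydrolyses the dibromomethyl group and both acetates to give 2.

**Step 4 (deacetylation).** A phenoxide para to the benzylic ether can fragment the ether through a p-quinone methide, and the free bromocatechols are air-sensitive in base. The fallback sets out from 2 and comes back at 6; it uses no protecting groups and forms the ether last. NaBH4 in THF/EtOH at 0 °C reduces 2 to 3,4,6-tribromo-5-(hydroxymethyl)benzene-1,2-diol F7. This is then dimerised by acid-catalysed dehydration (TsOH 5 mol %, MeNO2, 4 Å MS, 50 °C, 0.5 M) through the p-hydroxybenzyl cation/p-quinone methide. Because the ring is fully substituted, Friedel–Crafts C-alkylation is impossible and only O-alkylation to 6 remains.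

## Further compounds

F1 | step 3 | 3,4,6-tribromo-5-(hydroxymethyl)-1,2-phenylene diacetate | OCc1c(Br)c(Br)c(OC(C)=O)c(OC(C)=O)c1Br
F2 | step 3 | 3,4,6-tribromo-5-(bromomethyl)-1,2-phenylene diacetate | BrCc1c(Br)c(Br)c(OC(C)=O)c(OC(C)=O)c1Br
F3 | step 1 | 4-methylbenzene-1,2-diol | Cc1ccc(O)c(O)c1
F4 | step 1 | 3,4,6-tribromo-5-methylbenzene-1,2-diol | Cc1c(Br)c(Br)c(O)c(O)c1Br
F5 | step 1 | 3,4,6-tribromo-5-methyl-1,2-phenylene diacetate | Cc1c(Br)c(Br)c(OC(C)=O)c(OC(C)=O)c1Br
F6 | step 1 | 3,4,6-tribromo-5-(dibromomethyl)-1,2-phenylene diacetate | BrC(Br)c1c(Br)c(Br)c(OC(C)=O)c(OC(C)=O)c1Br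
F7 | step 4 | 3,4,6-tribromo-5-(hydroxymethyl)benzene-1,2-diol | OCc1c(Br)c(Br)c(O)c(O)c1Br
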